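**Retrosynthetic overview**
- The 4-hydroxystyryl unit is attached last by a Claisen–Schmidt condensation. The benzene ring of the benzofuran is carried as a cyclohexane-1,3-dione vinylogous ester, C-acetylated at C5 through its enolate and dehydrogenated late.
- Key disconnection: ring carbon C2 to the side-chain carbinol carbon. The bond is made by a 1,2-metalate shift in a three-component enantioselective conjunctive cross-coupling of a sulcatone-derived alkenylboronate, a vinyl metal (C2 and C3 of the furan ring) and 2-bromo-3-ethoxycyclohexenone (C3a).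
- Enabling feature: the array C3a (sp2, flanked by the oxygenated carbons C4 and C7a)–C3H2–C2H(O1)–C(OH)(CH3). The C2–O1 bond is the retron of a C–B bond, C3a that of an alpha-halo vinylogous ester, and the carbinol carbon with its methyl group that of a 1,1-disubstituted alkenyl group able to migrate from boron.
- The C2 carbinol formed in the key step directs a matched Sharpless epoxidation that sets the tertiary centre. Hydride opening of the oxirane then gives the methyl carbinol.
- Ring order: the carbocycle is bought; the dihydrofuran ring is closed by vinylogous transesterification (retention at C2); the carbocycle is aromatised with DDQ; the second arene is bought.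

Key step: step 4

Assumption: the MandyPhos antipode that delivers the (S)-boronate is chosen by analogy with the known sense of induction; if the other antipode is needed, only the ligand is exchanged.

**Step 1**
Reactants: 1 6-methylhept-5-en-2-one (sulcatone)
Product: 2 6-methylhepta-1,5-dien-2-yl trifluoromethanesulfonate
Conditions: LDA, THF, −78 °C; PhNTf2, −78 °C → rt
Reagents that add atoms: N-phenylbis(trifluoromethanesulfonimide), O=S(=O)(N(c1ccccc1)S(=O)(=O)C(F)(F)F)C(F)(F)F
Why: Kinetic deprotonation of a methyl ketone by LDA takes place at the methyl group, and O-sulfonylation of this less substituted lithium enolate (enol triflate formation) fixes the terminal 1,1-disubstituted alkene; no stereocentre is formed.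

**Step 2**
Reactants: 2 6-methylhepta-1,5-dien-2-yl trifluoromethanesulfonate
Product: 3 4,4,5,5-tetramethyl-2-(6-methylhepta-1,5-dien-2-yl)-1,3,2-dioxaborolane
Conditions: B2pin2, PdCl2(PPh3)2 (cat.), PPh3, KOPh, toluene, 50 °C
Reagents that add atoms: bis(pinacolato)diboron, CC1(C)OB(OC1(C)C)B1OC(C)(C)C(C)(C)O1
Why: The Miyaura borylation of alkenyl triflates replaces the triflate by a pinacolboryl group at the same carbon without moving the double bond, and the isolated trisubstituted alkene does not take part.

**Step 3**
Reactants: 4 3-ethoxycyclohex-2-en-1-one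
Product: 5 2-bromo-3-ethoxycyclohex-2-en-1-one
Conditions: NBS, CH2Cl2, 0 °C, dark
Reagents that add atoms: N-bromosuccinimide, O=C1CCC(=O)N1Br
Why: The push-pull alkene of a vinylogous ester is nucleophilic at its alpha carbon, so electrophilic bromination followed by loss of a proton places the halogen only at C2, the future C3a.

**Step 4**
Reactants: 3 4,4,5,5-tetramethyl-2-(6-methylhepta-1,5-dien-2-yl)-1,3,2-dioxaborolane; 5 2-bromo-3-ethoxycyclohex-2-en-1-one; 6 vinylmagnesium bromide
Product: 9 3-ethoxy-2-[(2S)-2-hydroxy-7-methyl-3-methylideneoct-6-en-1-yl]cyclohex-2-en-1-one, via sodium bis(alkenyl)borate 7 (not isolated), via (S)-allylboronate 8 (not isolated)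
Conditions: 3, 6, THF, 0 °C → rt; NaOTf, DMSO; 5, Pd(OAc)2 (cat.), MandyPhos (cat.), 40–60 °C; then 30% H2O2, pH 7 buffer, THF, 0 °C → rt
Reagents that add atoms: hydrogen peroxide, OO
Why: Vinylmagnesium bromide adds to the boron atom of 3 (NaOTf drives ate formation and takes up bromide), and the cationic alkenylpalladium(II) complex formed from 5 by oxidative addition binds the unsubstituted vinyl group of 7, the least hindered of its three alkenes. Anti to palladium, the 1,1-disubstituted C8 alkenyl group then shifts from boron to the adjacent vinyl carbon (1,2-metalate rearrangement), which forms the bond between the future ring carbon C2 and the future carbinol carbon, and reductive elimination from the resulting alkyl(alkenyl)palladium joins C3 to C3a. The closest known reaction type is the enantioselective palladium-catalysed conjunctive cross-coupling of non-symmetric bis(alkenyl)borates with C(sp2) electrophiles, in which the more substituted alkenyl group migrates and an alpha-chiral allylboronate results. No ring is closed in this step. The one new stereocentre is set by the chiral bisphosphine, which selects the face of the vinyl group that palladium binds, and the buffered peroxide oxidation replaces boron by oxygen with retention. The step needs selectivity for the conjunctive pathway over direct transfer of an alkenyl group to palladium and for vinyl activation over activation of the other alkenes, which the pinacol ligand on boron, the wide-bite-angle ligand and the substitution pattern of 7 secure, while the vinylogous ester carbonyl group is too weak an electrophile to be attacked by the borate or allylated by 8.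

**Step 5**
Reactants: 9 3-ethoxy-2-[(2S)-2-hydroxy-7-methyl-3-methylideneoct-6-en-1-yl]cyclohex-2-en-1-one
Product: 10 3-ethoxy-2-{(2S)-2-hydroxy-2-[(2R)-2-(4-methylpent-3-en-1-yl)oxiran-2-yl]ethyl}cyclohex-2-en-1-one
Conditions: Ti(OiPr)4 (cat.), L-(+)-DIPT (cat.), t-BuOOH, 4 Å MS, CH2Cl2, −20 °C
Reagents that add atoms: tert-butyl hydroperoxide, CC(C)(C)OO
Why: In the Sharpless asymmetric epoxidation titanium binds the secondary allylic alcohol, so only the 1,1-disubstituted allylic alkene is oxidised (not the remote trisubstituted or the push-pull ring alkene), and for the (S)-carbinol L-(+)-DIPT is the matched ligand that gives the erythro epoxy alcohol and thereby fixes the future tertiary carbinol carbon as the (R)-oxirane, while residual (R)-alcohol reacts slowly and is removed (kinetic resolution).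

**Step 6**
Reactants: 10 3-ethoxy-2-{(2S)-2-hydroxy-2-[(2R)-2-(4-methylpent-3-en-1-yl)oxiran-2-yl]ethyl}cyclohex-2-en-1-one
Product: 12 (2S)-2-[(2S)-2-hydroxy-6-methylhept-5-en-2-yl]-3,5,6,7-tetrahydro-1-benzofuran-4(2H)-one, via (2S,3S)-diol 11 (not isolated)
Conditions: LDA (2.1 equiv), THF, −78 °C; LiEt3BH, −78 → 0 °C; aq. work-up; crude 11, PPTS (cat.), 4 Å MS, CH2Cl2, rt → 40 °C
Reagents that add atoms: none
Why: Prior conversion of the vinylogous ester into its cross-conjugated lithium enolate shields the carbonyl group, so the SN2 hydride opening of the oxirane CH2 by LiEt3BH gives the methyl carbinol with the tertiary C–O stereocentre untouched, and mild acid then lets the secondary hydroxyl group displace ethanol (vinylogous transesterification, 5-exo attack on the protonated enol ether, retention at the carbinol carbon because its C–O bond is not broken), the tertiary hydroxyl group being too hindered to compete.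

**Step 7**
Reactants: 12 (2S)-2-[(2S)-2-hydroxy-6-methylhept-5-en-2-yl]-3,5,6,7-tetrahydro-1-benzofuran-4(2H)-one
Product: 13 1-[(2S)-4-hydroxy-2-[(2S)-2-hydroxy-6-methylhept-5-en-2-yl]-2,3,6,7-tetrahydro-1-benzofuran-5-yl]ethan-1-one (enol form of the 5-acetyl ketone)
Conditions: LDA (2.2 equiv), THF, −78 °C; 1-acetylbenzotriazole, −78 → 0 °C
Reagents that add atoms: 1-acetyl-1H-benzotriazole, CC(=O)n1nnc2ccccc12
Why: Kinetic deprotonation of a 3-alkoxyenone takes place at the alpha' carbon (C5), a 1-acylbenzotriazole transfers its acyl group to the carbon of lithium enolates (Claisen-type C-acylation), the tertiary alkoxide takes up the acidic proton of the beta-diketone, and no new stereocentre remains because C5 is enolised.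

**Step 8**
Reactants: 13 1-[(2S)-4-hydroxy-2-[(2S)-2-hydroxy-6-methylhept-5-en-2-yl]-2,3,6,7-tetrahydro-1-benzofuran-5-yl]ethan-1-one
Product: 14 1-[(2S)-4-hydroxy-2-[(2S)-2-hydroxy-6-methylhept-5-en-2-yl]-2,3-dihydro-1-benzofuran-5-yl]ethan-1-one
Conditions: DDQ (1.1 equiv), 1,4-dioxane, rt
Reagents that add atoms: none
Why: The enol 13 is a 1,3-cyclohexadiene with only C6 and C7 left at the sp3 level, so hydride abstraction by DDQ and loss of a proton (quinone dehydrogenation) should give the benzene ring at room temperature, where the isolated alkene, the tertiary alcohol, the dihydrofuran ring and both stereocentres are left alone.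

**Step 9**
Reactants: 14 1-[(2S)-4-hydroxy-2-[(2S)-2-hydroxy-6-methylhept-5-en-2-yl]-2,3-dihydro-1-benzofuran-5-yl]ethan-1-one; 15 4-hydroxybenzaldehyde
Product: 16 (2E)-1-[(2S)-4-hydroxy-2-[(2S)-2-hydroxy-6-methylhept-5-en-2-yl]-2,3-dihydro-1-benzofuran-5-yl]-3-(4-hydroxyphenyl)prop-2-en-1-one
Conditions: KOH (excess), EtOH–H2O, rt → 40 °C; then dilute HCl to pH 5, 0 °C
Reagents that add atoms: none
Why: The Claisen–Schmidt condensation of a 2-hydroxyacetophenone with an aromatic aldehyde proceeds through aldol addition and E1cB loss of water to the conjugated (E)-enone, the thermodynamic alkene isomer, and strong base touches neither the ether and carbinol stereocentres nor the alkene.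

**Compound list**
1 | 6-methylhept-5-en-2-one | CC(=O)CCC=C(C)C | starting material
2 | 6-methylhepta-1,5-dien-2-yl trifluoromethanesulfonate | C=C(CCC=C(C)C)OS(=O)(=O)C(F)(F)F | intermediate
3 | 4,4,5,5-tetramethyl-2-(6-methylhepta-1,5-dien-2-yl)-1,3,2-dioxaborolane | C=C(CCC=C(C)C)B1OC(C)(C)C(C)(C)O1 | intermediate
4 | 3-ethoxycyclohex-2-en-1-one | CCOC1=CC(=O)CCC1 | starting material
5 | 2-bromo-3-ethoxycyclohex-2-en-1-one | CCOC1=C(Br)C(=O)CCC1 | intermediate
6 | vinylmagnesium bromide | C=C[Mg]Br | starting material
7 | sodium (6-methylhepta-1,5-dien-2-yl)(vinyl)(pinacolato)borate | C=C[B-]1(C(=C)CCC=C(C)C)OC(C)(C)C(C)(C)O1.[Na+] | intermediate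
8 | 3-ethoxy-2-[(2S)-7-methyl-3-methylidene-2-(4,4,5,5-tetramethyl-1,3,2-dioxaborolan-2-yl)oct-6-en-1-yl]cyclohex-2-en-1-one | CCOC1=C(C[C@H](B2OC(C)(C)C(C)(C)O2)C(=C)CCC=C(C)C)C(=O)CCC1 | intermediate
9 | 3-ethoxy-2-[(2S)-2-hydroxy-7-methyl-3-methylideneoct-6-en-1-yl]cyclohex-2-en-1-one | CCOC1=C(C[C@H](O)C(=C)CCC=C(C)C)C(=O)CCC1 | intermediate
10 | 3-ethoxy-2-{(2S)-2-hydroxy-2-[(2R)-2-(4-methylpent-3-en-1-yl)oxiran-2-yl]ethyl}cyclohex-2-en-1-one | CCOC1=C(C[C@H](O)[C@@]2(CCC=C(C)C)CO2)C(=O)CCC1 | intermediate
11 | 2-[(2S,3S)-2,3-dihydroxy-3,7-dimethyloct-6-en-1-yl]-3-ethoxycyclohex-2-en-1-one | CCOC1=C(C[C@H](O)[C@@](C)(O)CCC=C(C)C)C(=O)CCC1 | intermediate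
12 | (2S)-2-[(2S)-2-hydroxy-6-methylhept-5-en-2-yl]-3,5,6,7-tetrahydro-1-benzofuran-4(2H)-one | CC(C)=CCC[C@](C)(O)[C@@H]1CC2=C(O1)CCCC2=O | intermediate
13 | 1-[(2S)-4-hydroxy-2-[(2S)-2-hydroxy-6-methylhept-5-en-2-yl]-2,3,6,7-tetrahydro-1-benzofuran-5-yl]ethan-1-one | CC(C)=CCC[C@](C)(O)[C@@H]1CC2=C(O1)CCC(C(C)=O)=C2O | intermediate
14 | 1-[(2S)-4-hydroxy-2-[(2S)-2-hydroxy-6-methylhept-5-en-2-yl]-2,3-dihydro-1-benzofuran-5-yl]ethan-1-one | CC(C)=CCC[C@](C)(O)[C@@H]1Cc2c(ccc(C(C)=O)c2O)O1 | intermediate
15 | 4-hydroxybenzaldehyde | O=Cc1ccc(O)cc1 | starting material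
16 | (2E)-1-[(2S)-4-hydroxy-2-[(2S)-2-hydroxy-6-methylhept-5-en-2-yl]-2,3-dihydro-1-benzofuran-5-yl]-3-(4-hydroxyphenyl)prop-2-en-1-one | CC(C)=CCC[C@](C)(O)[C@@H]1Cc2c(ccc(C(=O)/C=C/c3ccc(O)cc3)c2O)O1 | target

**Step count**
Total step count: 9. Longest linear sequence: 8 (steps 1, 2, 4, 5, 6, 7, 8, 9).

**Steps most likely to fail**

1. **Step 4.**
   - What may go wrong: slow oxidative addition of the hindered bromide or inhibition by halide may let direct alkenyl transfer to palladium or protodeboronation outrun the metalate shift, and the crowded alkenylpalladium may lower the facial selectivity.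
   - Fallback: it sets out from 5 and 2 and returns at 9.
   - A Stille coupling of 5 with allyltributylstannane would give 2-allyl-3-ethoxycyclohex-2-en-1-one F1.
   - Lemieux–Johnson cleavage (OsO4 cat., NaIO4) of its terminal alkene would give (2-ethoxy-6-oxocyclohex-1-en-1-yl)acetaldehyde F2.
   - A catalytic asymmetric Nozaki–Hiyama–Kishi coupling of F2 with the alkenyl triflate 2 (CrCl2, NiCl2 cat., chiral sulfonamide ligand) would form the same carbon–carbon bond chemoselectively at the aldehyde and give 9.
   - Step 5 then serves as a kinetic resolution that raises the enantiomeric purity.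

2. **Step 6.**
   - What may go wrong: incomplete masking may allow 1,2-reduction of the vinylogous ester, the lithium alkoxide may trigger Payne migration of the oxirane before hydride arrives, and the acid step may be slow.
   - Fallback: it sets out from 10 and returns at 13.
   - The ring is closed first with catalytic PPTS, when the secondary hydroxyl group is the only one present. This gives (2S)-2-[(2R)-2-(4-methylpent-3-en-1-yl)oxiran-2-yl]-3,5,6,7-tetrahydro-1-benzofuran-4(2H)-one F3.
   - C5 is then acetylated as in step 7 to give the enolised 5-acetyl oxirane F4.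
   - Treatment with excess LiEt3BH first deprotonates the beta-diketone. The delocalised enolate protects both carbonyl groups while the second equivalent opens the oxirane to give 13.

3. **Step 7.**
   - What may go wrong: O-acylation of the enolate, acylation of the tertiary alkoxide, or proton exchange between product and enolate may stop the conversion.
   - Fallback: it sets out from 12 and returns at 13.
   - The same dianion is added to acetaldehyde (aldol addition, no acidic product) to give the 5-(1-hydroxyethyl) ketone F5 as a mixture at the two new centres.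
   - Dess–Martin oxidation of the secondary alcohol, which cannot touch the tertiary one, erases both new centres and gives 13.

**Further compounds**
F1 | step 4 | 2-allyl-3-ethoxycyclohex-2-en-1-one | CCOC1=C(CC=C)C(=O)CCC1
F2 | step 4 | (2-ethoxy-6-oxocyclohex-1-en-1-yl)acetaldehyde | CCOC1=C(CC=O)C(=O)CCC1
F3 | step 6 | (2S)-2-[(2R)-2-(4-methylpent-3-en-1-yl)oxiran-2-yl]-3,5,6,7-tetrahydro-1-benzofuran-4(2H)-one | CC(C)=CCC[C@@]1(CO1)[C@@H]2CC3=C(O2)CCCC3=O
F4 | step 6 | 1-[(2S)-4-hydroxy-2-[(2R)-2-(4-methylpent-3-en-1-yl)oxiran-2-yl]-2,3,6,7-tetrahydro-1-benzofuran-5-yl]ethan-1-one | CC(C)=CCC[C@@]1(CO1)[C@@H]2CC3=C(O2)CCC(C(C)=O)=C3O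
F5 | step 7 | (2S)-5-(1-hydroxyethyl)-2-[(2S)-2-hydroxy-6-methylhept-5-en-2-yl]-3,5,6,7-tetrahydro-1-benzofuran-4(2H)-one | CC(C)=CCC[C@](C)(O)[C@@H]1CC2=C(O1)CCC(C(C)O)C2=O
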